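**Plan**
- Feature: the target is one cyclopentene ring whose unsubstituted C3=C4 double bond lies opposite the quaternary C1 (OH, tridecanoyl), flanked by C2 (OH) and C5 (OAc). Cutting C3=C4 leaves an acyclic hepta-1,6-diene whose C2–C1–C5 triol has the C4–C3–C2 pattern of D-glucose.
- Further cuts: the terminal C=C on the acetoxy side (aldehyde methylenation); that aldehyde together with the other vinyl group (zinc fragmentation of a 6-iodo methyl glucopyranoside); the C1–acyl unit (Wittig alkene at sugar C3, then dihydroxylation and oxidation).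
- Forward order: methyl 4,6-O-benzylidene-α-D-glucopyranoside, C13 chain joined at sugar C3, pyranose ring opened, then the cyclopentene (the only ring of the target) closed last.
- Stereochemistry: target C5 and C2 are glucose C2 and C4; C1 is set by osmylation of the exocyclic alkene from its equatorial face. O4 sits in the benzylidene acetal while O2 is handled separately, so the acetate is placed on O2 without any desymmetrisation.

Key step: step 13

Remark: sugar numbering (C1–C6, side-chain carbon C1′) is used for 1–14; alkene 6 and diol 7 are carried as mixtures at C1′ (alkene geometry, carbinol configuration), which converge at ketone 8.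

**Step 1**
Reactants: 1 methyl 4,6-O-benzylidene-α-D-glucopyranoside
Product: 2 methyl 4,6-O-benzylidene-2-O-(4-methoxybenzyl)-α-D-glucopyranoside
Conditions: 4-methoxybenzyl chloride, Bu4NHSO4 (cat.), aq NaOH, CH2Cl2, reflux
Reagents that add atoms: 4-methoxybenzyl chloride, COc1ccc(CCl)cc1
Why: Phase-transfer Williamson etherification, in which the 2-OH, acidified by the neighbouring anomeric acetal, should be alkylated in preference to the 3-OH, the established regiochemistry for this α-glucoside diol.

**Step 2**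
Reactants: 2 methyl 4,6-O-benzylidene-2-O-(4-methoxybenzyl)-α-D-glucopyranoside
Product: 3 methyl 4,6-O-benzylidene-2-O-(4-methoxybenzyl)-α-D-ribo-hexopyranosid-3-ulose
Conditions: Dess–Martin periodinane, pyridine, CH2Cl2, 0 → 25 °C
Reagents that add atoms: none
Why: Dess–Martin oxidation of the only free secondary alcohol; the acetal, glycoside and benzyl ether are inert and the non-basic medium avoids β-elimination of the ulose.

**Step 3**
Reactants: 3 methyl 4,6-O-benzylidene-2-O-(4-methoxybenzyl)-α-D-ribo-hexopyranosid-3-ulose; 4 tridecyltriphenylphosphonium bromide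
Product: 6 methyl 4,6-O-benzylidene-3-deoxy-2-O-(4-methoxybenzyl)-3-C-tridecylidene-α-D-ribo-hexopyranoside, via tridecylidenetriphenylphosphorane 5 (not isolated)
Conditions: 4, KN(SiMe3)2, THF, 0 °C; then 3, −78 → 25 °C
Reagents that add atoms: tridecyltriphenylphosphonium bromide 4 (the reactant above), CCCCCCCCCCCCC[P+](c1ccccc1)(c1ccccc1)c1ccccc1.[Br-]
Why: Wittig olefination of the ketone with a salt-free non-stabilised ylide, the standard entry to 3-C-alkylidene sugars; alkene geometry is immaterial because C1′ later becomes a carbonyl carbon.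

**Step 4**
Reactants: 6 methyl 4,6-O-benzylidene-3-deoxy-2-O-(4-methoxybenzyl)-3-C-tridecylidene-α-D-ribo-hexopyranoside
Product: 7 methyl 4,6-O-benzylidene-3-C-(1-hydroxytridecyl)-2-O-(4-methoxybenzyl)-α-D-glucopyranoside
Conditions: OsO4 (cat.), N-methylmorpholine N-oxide, acetone/H2O, 25 °C
Reagents that add atoms: N-methylmorpholine N-oxide, C[N+]1([O-])CCOCC1 (oxygen relayed through osmium tetroxide, O=[Os](=O)(=O)=O); water, O
Why: Upjohn dihydroxylation, in which the axial anomeric methoxy group shields the axial side of the exocyclic alkene, so osmium tetroxide should add from the equatorial (β) side and make the new C3–O bond equatorial (gluco configuration), the same facial preference that directs nucleophiles onto the parent 3-ulose.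

**Step 5**
Reactants: 7 methyl 4,6-O-benzylidene-3-C-(1-hydroxytridecyl)-2-O-(4-methoxybenzyl)-α-D-glucopyranoside
Product: 8 methyl 4,6-O-benzylidene-2-O-(4-methoxybenzyl)-3-C-tridecanoyl-α-D-glucopyranoside
Conditions: Dess–Martin periodinane, pyridine, CH2Cl2, 0 → 25 °C
Reagents that add atoms: none
Why: Dess–Martin oxidation of the secondary C1′ alcohol to the ketone; the tertiary C3 hydroxyl cannot be oxidised and the neutral medium avoids glycol cleavage and retro-aldol opening.

**Step 6**
Reactants: 8 methyl 4,6-O-benzylidene-2-O-(4-methoxybenzyl)-3-C-tridecanoyl-α-D-glucopyranoside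
Product: 9 methyl 4,6-O-benzylidene-3-C-tridecanoyl-α-D-glucopyranoside
Conditions: DDQ, CH2Cl2/H2O, 0 → 25 °C
Reagents that add atoms: none
Why: Oxidative cleavage of the 4-methoxybenzyl ether by DDQ (hydride abstraction, then hydrolysis of the oxocarbenium ion), to which the unsubstituted benzylidene acetal, the ketone and the tertiary alcohol are inert.

**Step 7**
Reactants: 9 methyl 4,6-O-benzylidene-3-C-tridecanoyl-α-D-glucopyranoside
Product: 10 methyl 2-O-acetyl-4,6-O-benzylidene-3-C-tridecanoyl-α-D-glucopyranoside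
Conditions: Ac2O, pyridine, DMAP (cat.), CH2Cl2, 0 °C
Reagents that add atoms: acetic anhydride, CC(=O)OC(C)=O
Why: DMAP-catalysed acylation of the only secondary hydroxyl; the tertiary, carbonyl-flanked C3–OH is too hindered to be acetylated at 0 °C.

**Step 8**
Reactants: 10 methyl 2-O-acetyl-4,6-O-benzylidene-3-C-tridecanoyl-α-D-glucopyranoside
Product: 11 methyl 2-O-acetyl-3-C-tridecanoyl-α-D-glucopyranoside
Conditions: H2 (1 atm), Pd(OH)2/C, EtOAc/MeOH, 25 °C
Reagents that add atoms: none
Why: Hydrogenolysis of the benzylidene acetal under neutral conditions, which rules out acetyl migration; no alkene is present yet and the hindered dialkyl ketone is not reduced.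

**Step 9**
Reactants: 11 methyl 2-O-acetyl-3-C-tridecanoyl-α-D-glucopyranoside
Product: 12 methyl 2-O-acetyl-6-deoxy-6-iodo-3-C-tridecanoyl-α-D-glucopyranoside
Conditions: I2, PPh3, imidazole, toluene/MeCN, 60 °C
Reagents that add atoms: iodine, II
Why: Garegg–Samuelsson (Appel-type) iodination, in which the primary 6-OH is displaced through its alkoxyphosphonium salt far faster than the secondary 4-OH or the tertiary 3-OH.

**Step 10**
Reactants: 12 methyl 2-O-acetyl-6-deoxy-6-iodo-3-C-tridecanoyl-α-D-glucopyranoside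
Product: 13 methyl 2-O-acetyl-4-O-(tert-butyldimethylsilyl)-6-deoxy-6-iodo-3-C-tridecanoyl-α-D-glucopyranoside
Conditions: TBSOTf, 2,6-lutidine, CH2Cl2, −40 → 0 °C
Reagents that add atoms: tert-butyldimethylsilyl trifluoromethanesulfonate, CC(C)(C)[Si](C)(C)OS(=O)(=O)C(F)(F)F
Why: Silylation with the silyl triflate, which the hindered equatorial 4-OH requires; the tertiary hydroxyl reacts more slowly still and low temperature suppresses silyl enol ether formation at the ketone.

**Step 11**
Reactants: 13 methyl 2-O-acetyl-4-O-(tert-butyldimethylsilyl)-6-deoxy-6-iodo-3-C-tridecanoyl-α-D-glucopyranoside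
Product: 14 2-O-acetyl-4-O-(tert-butyldimethylsilyl)-5,6-dideoxy-3-C-tridecanoyl-aldehydo-D-xylo-hex-5-enose
Conditions: Zn dust (activated), THF/H2O 4:1, sonication, 40 °C; crude product used at once
Reagents that add atoms: none
Why: Bernet–Vasella reductive fragmentation, in which zinc inserts into the C6–I bond and β-elimination of the ring oxygen opens the pyranoside to the C5=C6 alkene and the C1 aldehyde with loss of methanol; the 4-O-silyl group prevents re-closure to a lactol, and C2 and C4 are untouched.

**Step 12**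
Reactants: 14 2-O-acetyl-4-O-(tert-butyldimethylsilyl)-5,6-dideoxy-3-C-tridecanoyl-aldehydo-D-xylo-hex-5-enose
Product: 15 (3S,4R,5R)-5-(tert-butyldimethylsilyloxy)-4-hydroxy-4-tridecanoylhepta-1,6-dien-3-yl acetate
Conditions: CH2(ZnI)2 [from CH2I2, Zn, PbCl2 (cat.), THF], THF, 0 → 25 °C
Reagents that add atoms: diiodomethane, ICI
Why: Takai-type carbonyl methylenation with the geminal dizinc reagent, which is non-basic and aldehyde-selective, so the α-acetoxy stereocentre should not epimerise and the hindered ketone and the ester are spared.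

**Step 13**
Reactants: 15 (3S,4R,5R)-5-(tert-butyldimethylsilyloxy)-4-hydroxy-4-tridecanoylhepta-1,6-dien-3-yl acetate
Product: 16 (1S,4R,5R)-4-(tert-butyldimethylsilyloxy)-5-hydroxy-5-tridecanoylcyclopent-2-en-1-yl acetate
Conditions: second-generation Grubbs catalyst RuCl2(=CHPh)(PCy3)(H2IMes) (5 mol %), CH2Cl2 (0.005 M), 40 °C
Reagents that add atoms: none
Why: Ring-closing olefin metathesis by the Chauvin mechanism: the ruthenium benzylidene exchanges onto the less hindered, acetoxy-bearing vinyl group, the resulting alkylidene adds across the second vinyl group to give a ruthenacyclobutane, and cycloreversion releases the cyclopentene and, after turnover, ethylene. The closest known reaction type is the ring-closing metathesis of carbohydrate-derived, oxygenated hepta-1,6-dienes to cyclopentenols. The single ring is a five-membered carbocycle closed at the new C=C bond between the two internal vinyl carbons of a 1,6-diene, and only the cis-alkene is possible. No stereocentre is formed; all three are in place and none is allylic to an acidic hydrogen that the catalyst could scramble. The step needs cyclisation to outrun cross-metathesis and must tolerate the free tertiary alcohol and the ketone. High dilution, the fully substituted central carbon (which folds the two vinyl arms together) and the functional-group tolerance of the N-heterocyclic carbene catalyst should secure this.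

**Step 14**
Reactants: 16 (1S,4R,5R)-4-(tert-butyldimethylsilyloxy)-5-hydroxy-5-tridecanoylcyclopent-2-en-1-yl acetate
Product: 17 (1S,4R,5S)-4,5-dihydroxy-5-tridecanoylcyclopent-2-en-1-yl acetate
Conditions: HF·pyridine, THF/pyridine, 0 → 25 °C
Reagents that add atoms: none
Why: Fluoride-mediated desilylation under acidic conditions, which should avoid base-induced 1,3-acetyl migration between the cis oxygens (a path to the enantiomer) and retro-aldol cleavage of the β-hydroxy ketone.

**Compound list**
1 | methyl 4,6-O-benzylidene-α-D-glucopyranoside | CO[C@H]1O[C@@H]2CO[C@@H](c3ccccc3)O[C@H]2[C@H](O)[C@H]1O | starting material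
2 | methyl 4,6-O-benzylidene-2-O-(4-methoxybenzyl)-α-D-glucopyranoside | CO[C@H]1O[C@@H]2CO[C@@H](c3ccccc3)O[C@H]2[C@H](O)[C@H]1OCc4ccc(OC)cc4 | intermediate
3 | methyl 4,6-O-benzylidene-2-O-(4-methoxybenzyl)-α-D-ribo-hexopyranosid-3-ulose | CO[C@H]1O[C@@H]2CO[C@@H](c3ccccc3)O[C@H]2C(=O)[C@H]1OCc4ccc(OC)cc4 | intermediate
4 | tridecyltriphenylphosphonium bromide | CCCCCCCCCCCCC[P+](c1ccccc1)(c1ccccc1)c1ccccc1.[Br-] | starting material
5 | tridecylidenetriphenylphosphorane | CCCCCCCCCCCCC=P(c1ccccc1)(c1ccccc1)c1ccccc1 | intermediate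
6 | methyl 4,6-O-benzylidene-3-deoxy-2-O-(4-methoxybenzyl)-3-C-tridecylidene-α-D-ribo-hexopyranoside (alkene geometry mixed) | CO[C@H]1O[C@@H]2CO[C@@H](c3ccccc3)O[C@H]2C(=CCCCCCCCCCCCC)[C@H]1OCc4ccc(OC)cc4 | intermediate
7 | methyl 4,6-O-benzylidene-3-C-(1-hydroxytridecyl)-2-O-(4-methoxybenzyl)-α-D-glucopyranoside (C3–OH equatorial, side chain axial; C1′ mixed) | CO[C@H]1O[C@@H]2CO[C@@H](c3ccccc3)O[C@H]2[C@@](O)(C(O)CCCCCCCCCCCC)[C@H]1OCc4ccc(OC)cc4 | intermediate
8 | methyl 4,6-O-benzylidene-2-O-(4-methoxybenzyl)-3-C-tridecanoyl-α-D-glucopyranoside | CO[C@H]1O[C@@H]2CO[C@@H](c3ccccc3)O[C@H]2[C@@](O)(C(=O)CCCCCCCCCCCC)[C@H]1OCc4ccc(OC)cc4 | intermediate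
9 | methyl 4,6-O-benzylidene-3-C-tridecanoyl-α-D-glucopyranoside | CO[C@H]1O[C@@H]2CO[C@@H](c3ccccc3)O[C@H]2[C@@](O)(C(=O)CCCCCCCCCCCC)[C@H]1O | intermediate
10 | methyl 2-O-acetyl-4,6-O-benzylidene-3-C-tridecanoyl-α-D-glucopyranoside | CO[C@H]1O[C@@H]2CO[C@@H](c3ccccc3)O[C@H]2[C@@](O)(C(=O)CCCCCCCCCCCC)[C@H]1OC(C)=O | intermediate
11 | methyl 2-O-acetyl-3-C-tridecanoyl-α-D-glucopyranoside | CO[C@H]1O[C@H](CO)[C@@H](O)[C@@](O)(C(=O)CCCCCCCCCCCC)[C@H]1OC(C)=O | intermediate
12 | methyl 2-O-acetyl-6-deoxy-6-iodo-3-C-tridecanoyl-α-D-glucopyranoside | CO[C@H]1O[C@H](CI)[C@@H](O)[C@@](O)(C(=O)CCCCCCCCCCCC)[C@H]1OC(C)=O | intermediate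
13 | methyl 2-O-acetyl-4-O-(tert-butyldimethylsilyl)-6-deoxy-6-iodo-3-C-tridecanoyl-α-D-glucopyranoside | CO[C@H]1O[C@H](CI)[C@@H](O[Si](C)(C)C(C)(C)C)[C@@](O)(C(=O)CCCCCCCCCCCC)[C@H]1OC(C)=O | intermediate
14 | 2-O-acetyl-4-O-(tert-butyldimethylsilyl)-5,6-dideoxy-3-C-tridecanoyl-aldehydo-D-xylo-hex-5-enose, i.e. (2R,3R,4R)-2-acetoxy-4-(tert-butyldimethylsilyloxy)-3-hydroxy-3-tridecanoylhex-5-enal | CCCCCCCCCCCCC(=O)[C@]([C@@H](OC(C)=O)C=O)(O)[C@H](O[Si](C)(C)C(C)(C)C)C=C | intermediate
15 | (3S,4R,5R)-5-(tert-butyldimethylsilyloxy)-4-hydroxy-4-tridecanoylhepta-1,6-dien-3-yl acetate | CCCCCCCCCCCCC(=O)[C@]([C@@H](OC(C)=O)C=C)(O)[C@H](O[Si](C)(C)C(C)(C)C)C=C | intermediate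
16 | (1S,4R,5R)-4-(tert-butyldimethylsilyloxy)-5-hydroxy-5-tridecanoylcyclopent-2-en-1-yl acetate | CCCCCCCCCCCCC(=O)[C@]1(O)[C@H](O[Si](C)(C)C(C)(C)C)C=C[C@@H]1OC(C)=O | intermediate
17 | (1S,4R,5S)-4,5-dihydroxy-5-tridecanoylcyclopent-2-en-1-yl acetate | CCCCCCCCCCCCC(=O)[C@]1(O)[C@H](O)C=C[C@@H]1OC(C)=O | target

Total step count: 14. Longest linear sequence: 14 steps (1 → 17).

**Steps most likely to fail**

Step 3. The bulky, basic ylide may enolise the ulose instead of adding to it, leading to β-elimination of the anomeric methoxy group or epimerisation at C2 or C4. The fallback sets out from ketone 3 and installs the side chain one carbon at a time. Methylenation with methylenetriphenylphosphorane (from methyltriphenylphosphonium bromide and KN(SiMe3)2), a small and fast ylide, should give methyl 4,6-O-benzylidene-3-deoxy-2-O-(4-methoxybenzyl)-3-C-methylene-α-D-ribo-hexopyranoside F1. Dihydroxylation with OsO4 and N-methylmorpholine N-oxide from the same equatorial face should give methyl 4,6-O-benzylidene-3-C-(hydroxymethyl)-2-O-(4-methoxybenzyl)-α-D-glucopyranoside F2. Dess–Martin oxidation of the primary alcohol should give the 3-C-formyl glucoside F3. Addition of C12H25MgBr (excess, THF, −78 °C) to the aldehyde should then give diol 7, where the route is rejoined.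

Step 4. Osmylation of the crowded trisubstituted alkene may stall or occur on both faces, because the side chain has to take up the axial position beside the anomeric methoxy group. The fallback sets out from phosphonium salt 4 and builds the tertiary centre on a furanose template, where attack anti to a cis-fused 1,2-acetonide is the established course. Ylide 5 and commercial 1,2:5,6-di-O-isopropylidene-α-D-ribo-hexofuranos-3-ulose F4 should give 3-deoxy-1,2:5,6-di-O-isopropylidene-3-C-tridecylidene-α-D-ribo-hexofuranose F5. Osmylation on the convex face should give 3-C-(1-hydroxytridecyl)-1,2:5,6-di-O-isopropylidene-α-D-glucofuranose F6, and Dess–Martin oxidation the ketone 1,2:5,6-di-O-isopropylidene-3-C-tridecanoyl-α-D-glucofuranose F7. Hydrogen chloride in methanol at reflux (Fischer glycosidation with loss of both acetonides) should give methyl 3-C-tridecanoyl-α-D-glucopyranoside F8 after separation of anomers. Benzaldehyde dimethyl acetal with camphorsulfonic acid then gives 9, where the route is rejoined. This line is held in reserve because the anomer and ring-size distribution of the glycosidation is less predictable for this branched sugar.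

Step 12. The aldehyde may be lost through acetyl migration, retro-aldol cleavage or epimerisation at C2, or the dizinc reagent may be quenched by the tertiary hydroxyl before methylenation is complete. The fallback sets out from aldehyde 14 and divides the olefination into a two-stage Peterson sequence. Me3SiCH2MgCl premixed with CeCl3 (THF, −78 °C; non-basic and aldehyde-selective) should give the β-hydroxysilane (3S,4R,5R)-5-(tert-butyldimethylsilyloxy)-2,4-dihydroxy-4-tridecanoyl-1-(trimethylsilyl)hept-6-en-3-yl acetate F9. BF3·OEt2 in CH2Cl2 at 0 °C should then induce elimination of trimethylsilanol to give diene 15, where the route is rejoined.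

**Further compounds**
F1 | step 3 | methyl 4,6-O-benzylidene-3-deoxy-2-O-(4-methoxybenzyl)-3-C-methylene-α-D-ribo-hexopyranoside | CO[C@H]1O[C@@H]2CO[C@@H](c3ccccc3)O[C@H]2C(=C)[C@H]1OCc4ccc(OC)cc4
F2 | step 3 | methyl 4,6-O-benzylidene-3-C-(hydroxymethyl)-2-O-(4-methoxybenzyl)-α-D-glucopyranoside | CO[C@H]1O[C@@H]2CO[C@@H](c3ccccc3)O[C@H]2[C@@](O)(CO)[C@H]1OCc4ccc(OC)cc4
F3 | step 3 | methyl 4,6-O-benzylidene-3-C-formyl-2-O-(4-methoxybenzyl)-α-D-glucopyranoside | CO[C@H]1O[C@@H]2CO[C@@H](c3ccccc3)O[C@H]2[C@@](O)(C=O)[C@H]1OCc4ccc(OC)cc4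
F4 | step 4 | 1,2:5,6-di-O-isopropylidene-α-D-ribo-hexofuranos-3-ulose | CC1(C)O[C@@H]2C(=O)[C@@H]([C@H]3COC(C)(C)O3)O[C@@H]2O1
F5 | step 4 | 3-deoxy-1,2:5,6-di-O-isopropylidene-3-C-tridecylidene-α-D-ribo-hexofuranose | CC1(C)O[C@@H]2C(=CCCCCCCCCCCCC)[C@@H]([C@H]3COC(C)(C)O3)O[C@@H]2O1
F6 | step 4 | 3-C-(1-hydroxytridecyl)-1,2:5,6-di-O-isopropylidene-α-D-glucofuranose | CC1(C)O[C@@H]2[C@](O)(C(O)CCCCCCCCCCCC)[C@@H]([C@H]3COC(C)(C)O3)O[C@@H]2O1
F7 | step 4 | 1,2:5,6-di-O-isopropylidene-3-C-tridecanoyl-α-D-glucofuranose | CC1(C)O[C@@H]2[C@](O)(C(=O)CCCCCCCCCCCC)[C@@H]([C@H]3COC(C)(C)O3)O[C@@H]2O1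
F8 | step 4 | methyl 3-C-tridecanoyl-α-D-glucopyranoside | CO[C@H]1O[C@H](CO)[C@@H](O)[C@@](O)(C(=O)CCCCCCCCCCCC)[C@H]1O
F9 | step 12 | (3S,4R,5R)-5-(tert-butyldimethylsilyloxy)-2,4-dihydroxy-4-tridecanoyl-1-(trimethylsilyl)hept-6-en-3-yl acetate | CCCCCCCCCCCCC(=O)[C@]([C@@H](OC(C)=O)C(O)C[Si](C)(C)C)(O)[C@H](O[Si](C)(C)C(C)(C)C)C=C
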